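The readings are simulated with constants of no real substance.

In the elm run links could not pass 58.1% of the first end groups charged, because 0.50 M of second end groups stood against 0.86 M of first end groups. That made the second end groups the limiting reagent, and the readings levelled near 58.3%.

| flask | first end groups | second end groups | remark | time |
|---|---|---|---|---|
| elm | 0.86 M | 0.50 M | run made earlier |  |
| cedar | 0.86 M | 1.2 M | run made earlier |  |
| south-east | 0.86 M | 0.860 M |  | 100 min |
| north-east | 0.86 M | 1.30 M |  | 100 min |
| south | 0.86 M | 1.90 M |  | 100 min |

| run | time / min | links / % | first end groups / % |
|---|---|---|---|
| elm | 8.00 | 54.6 | 44.5 |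
| elm | 12.0 | 56.6 | 43.6 |
| elm | 20.0 | 58.3 | 43.5 |
| elm | 30.0 | 58.0 | 41.2 |
| elm | 40.0 | 57.2 | 42.1 |
| elm | 60.0 | 57.6 | 43.1 |
| elm | 90.0 | 56.8 | 42.5 |
| cedar | 5.00 | 89.4 | 8.6 |
| cedar | 15.0 | 96.5 | 0.5 |
| cedar | 30.0 | 93.0 | 0 |
| cedar | 40.0 | 91.6 | 0 |
| cedar | 60.0 | 87.3 | 0 |
| cedar | 80.0 | 85.8 | 0 |
| cedar | 90.0 | 83.2 | 0 |

(each reading ± 1 percentage point)

- the analysis behind the earlier runs scatters by 1 percentage point, standard deviation
- a reading or a percentage of links counts all its forms, free or not

1. which of the two there is more of at the end, south-east (links / over-reaction product)
2. which of the two there is more of at the end, north-east (links / over-reaction product)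
3. which of the two there is more of at the end, south (links / over-reaction product)
4. amount of links at the end, in percent of the first end groups charged, south-east
5. amount of links at the end, in percent of the first end groups charged, north-east
6. amount of links at the end, in percent of the first end groups charged, south

Cedar was the opposite case, with second end groups left over, and its links did not hold: they read 96.5% at 15.0 min and 83.2% at 90.0 min. I took this as leftover second end groups eating links, so I counted lifetimes. Those two readings gave 506 min for the link lifetime, the time in which links shrink by a factor e at cedar's excess of 0.340 M. I took it as inversely proportional to the excess c(second end groups) − c(first end groups) as charged, a pseudo-first-order view that holds the excess fixed.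

Then I ran south slowly in my head. In the first instants, the early cedar reading gave first end groups a lifetime of 0.644 min at south's charge, far shorter than the 165 min of links at south's excess, so links would form first. In the middle I expected links and 1.04 M of leftover second end groups, with the slow loss running. By the end, 100 min made 0.606 lifetimes, and my estimate for links was 54.6%. The tie with over-reaction product lies at 0.693 lifetimes, and my count stood below it, so I said links, narrowly. North-east, with a smaller excess than south, came to 77.4% by the same estimate. South-east was charged with 0.86 M of first end groups and 0.860 M of second end groups, so I made no count of lifetimes there.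

The forecast gave 95%, 77% and 54% for south-east, north-east and south, with links ahead in south, and called south “a long extrapolation and close to a tie”.

    first end groups + second end groups → links + by-product (k = 0.840 M⁻¹ min⁻¹)
    second end groups + links → over-reaction product (k = 0.0140 M⁻¹ min⁻¹)
    crystals ⇌ links, rate k3*(cs3 - [links]) while solid is left; crystals form when [links] > cs3 (solubility = 0.410 M, k = 1.60 min⁻¹)

South gave 47.0% of links against 53.0% of over-reaction product, so over-reaction product led there, while south-east gave 94.4% and north-east 77.2%. At the end south held 0% as crystals, north-east 29.6%. Read from south's own end, the link lifetime was 132 min against my 165 min, a count of 0.755 lifetimes, past the tie. In a neighbour of south charged with 1.1 M of second end groups, the cedar lifetime scales to 716 min, and the count gives an estimate of 87.0% of links. That flask gave 87.1%, with 39.5% as crystals.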